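The ratio of target made to catalyst charged is what we ask of the delta flask first, before any mechanism.

| setting | delta | eta | flask |
|---|---|---|---|
| starting material | 0.050 M | 0.10 M | 0.050 M |
| second substrate | 0.25 M | 0.25 M | 0.250 M |
| free enzyme | 25 µM | 25 µM | 25 µM |
| temperature | 5 °C | 0 °C | 5 °C |
| remark | the very flask that is asked about, followed so far | run made earlier |  |
| time |  |  | 8.0 h |

| run | time / min | target / % |
|---|---|---|
| delta | 90.0 | 39.8 |
| delta | 180 | 48.0 |
| delta | 300 | 49.4 |
| delta | 360 | 48.9 |
| delta | 480 | 49.6 |
| eta | 10.0 | 3.7 |
| eta | 20.0 | 7.0 |
| eta | 30.0 | 8.4 |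
| eta | 40.0 | 11.6 |
| eta | 50.0 | 13.7 |

(readings scatter by 0.5 percentage points)

- Friday's: at 8.0 h add second substrate, 50.0% of the amount charged, then wait 2.5 h
- Thursday's: at 8.0 h raise the temperature by 15 K, then wait 2.5 h
- Tuesday's: at 8.0 h take out 90% of the first product then present, then wait 2.5 h
- Monday's: change nothing and wait 2.5 h more
- Sunday's: at 8.0 h add free enzyme, 100% of the amount charged, then wait 2.5 h

- what is added takes up no volume worth counting
- on the list of suspects stand: free enzyme -> unfolded enzyme; starting material + free enzyme <-> first complex; first complex <-> loaded enzyme + first product; second substrate + loaded enzyme <-> second complex; second complex -> free enzyme + target; second substrate -> decomposed reagent; first complex -> spent catalyst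

* target, in percent of the starting material first charged, at 8.0 h
* which option adds most target ("none" when 2 percentage points or less is all one gets) (Friday's / Thursday's / Tuesday's / Monday's / Sunday's / none)
* target present, in percent of the starting material first charged, after Thursday's
* target present, in percent of the starting material first charged, after Monday's

The delta readings stop climbing: 49.4% at 300 min and 49.6% at 480 min differ by 0.2 percentage points, less than the scatter of 0.5 points. Averaged from 300 min on, the plateau reads 49.3%, and this is our answer for 8.0 h. So c(target) is 0.0247 M, and the turnover capacity (the total turnover number), target on the plateau over catalyst charged, is 986.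

But is the catalyst what stopped? Perhaps a reagent gave out instead. The plateau leaves 50.7% of the starting material unconverted, and turnover accounts for 9.86% of the second substrate charged, so the round itself has exhausted neither charge. The objection remains that second substrate may also decay by itself, as the list of suspects allows, and these readings do not show c(second substrate). We cannot compute that away, so catalyst loss stays a bet.

Does the capacity survive the eta run? Its last reading stands at 548 turnovers, below the capacity, so eta does not contradict it, though it does not test it either. Taken at face value, Sunday's new catalyst would add 49.3% of the charge. But that catalyst would meet a medium already holding first product and less second substrate, so we treat this as a high estimate, not a bound; it stands above the margin of 2 points.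

The forecast gives 49.5% (48.9% to 50.1%), slightly above our plateau, then 49.6% after Thursday's and 49.5% after Monday's, and it names Sunday's: “Fresh enzyme should restart the reaction”.

The delta flask gives 49.6%, then 49.6% after Thursday's and 49.6% after Monday's; Sunday's adds 9.2 points, and Tuesday's 0.046 points.

    free enzyme → unfolded enzyme (k = 9.52 × 10⁻⁴ min⁻¹, Ea = 240 kJ mol⁻¹)
    starting material + free enzyme ⇌ first complex (K = 7.90 M⁻¹, k = 1.19 × 10⁵ M⁻¹ min⁻¹, Ea = 38.0 kJ mol⁻¹, ΔH = −56.0 kJ mol⁻¹)
    first complex ⇌ loaded enzyme + first product (K = 0.0690 M, k = 366 min⁻¹, Ea = 66.0 kJ mol⁻¹, ΔH = 20.0 kJ mol⁻¹)
    second substrate + loaded enzyme ⇌ second complex (K = 6.58 M⁻¹, k = 1780 M⁻¹ min⁻¹, Ea = 40.0 kJ mol⁻¹, ΔH = −58.0 kJ mol⁻¹)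
    second complex → free enzyme + target (k = 38.1 min⁻¹, Ea = 61.0 kJ mol⁻¹)
    second substrate → decomposed reagent (k = 0.00249 min⁻¹, Ea = 85.0 kJ mol⁻¹)
    first complex → spent catalyst (k = 0.137 min⁻¹, Ea = 78.0 kJ mol⁻¹)
    (constants at 5 °C)

Sunday's gain in 2.5 h comes to 184 turnovers per added enzyme, against the 986 read for the first charge. Reckoned with that capacity, a neighbour flask with 0.020 M of starting material is allowed 123% of its charge; it gives 95.6%, which is 764 turnovers, with 19.0% of its catalyst still free enzyme. The delta flask has stopped in target: at 4800 min it reads 49.6%, with starting material at 50.4%. Its second substrate still moves, from 26.8% at 480 min to 0% at 4800 min, while decomposed reagent climbs from 0.158 M to 0.225 M.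

The numbers in the tables are calculated with constants of no real substance.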